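The numbers were drawn at random within sensible limits; the flask was simulated.

The ratio I wanted first was uptake over supply: how fast the starting complex takes dissolved incoming ligand, against how fast the gas refills the solution.

starting complex 1.5 M; leaving ligand 3.00 M; gas 56 mM (held); time 1.5 h

1. amount of complex with two exchanged at 1.5 h, in percent of the starting complex charged
2. the change that raises the amount of complex with two exchanged at 1.5 h, in percent of the starting complex charged most ("none" if none brings more than 2 percentage points) (winter / noon / none)
3. amount of complex with two exchanged at 1.5 h, in percent of the starting complex charged, after winter

- at the start none of incoming ligand is dissolved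
- run time (flask): 1.5 h

- winter: doubling the saturation concentration of gas, all else as stated
- noon: doubling the transfer coefficient of step 4, all else as stated

Uptake over supply = 0.019 M⁻¹ s⁻¹ × 1.5 M / 0.0074 s⁻¹ = 3.85

At the charge, uptake was faster than supply, so I took the ligand as steady, at one over one plus that ratio:

Fraction of saturation = 0.206

I held this opening value through the run. The first exchange is then pseudo-first-order, and its rate integrates in closed form:

Exposure = 0.019 M⁻¹ s⁻¹ × 0.206 × 56 mM × 1.5 h = 1.18

Fraction of starting complex left = exp(−exposure) = 30.6%

I call this number the ligand exposure: the rate of the first exchange per unit of starting complex, summed over the run.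

I reckoned the exposure at 2.37 for winter and at 1.96 for noon, so winter's was larger. But one number was not enough. The complex with two exchanged stands mid-chain, and the complex with one exchanged also turns into side product, a step that takes no ligand. By my reckoning, about half of the complex with one exchanged went on to the second exchange. So I gave no figure for the amount asked.

The forecast gave 21% (18% to 24%), noon as best, and 20% after winter (15% to 25%). It held that “doubling the transfer coefficient gives a milder speed-up”.

The simulation gave 21.1% for the flask and 20.5% after winter. The best change was noon, at 4.2 percentage points against −0.63 points for winter.

    complex with two exchanged + incoming ligand → leaving ligand + complex with three exchanged (k1 = 0.012 M⁻¹ s⁻¹)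
    complex with one exchanged → side product (k2 = 3.5 × 10⁻⁴ s⁻¹)
    starting complex + incoming ligand → leaving ligand + complex with one exchanged (k3 = 0.019 M⁻¹ s⁻¹)
    gas ⇌ incoming ligand, rate k4*(csat - [incoming ligand]) (k4 = 0.0074 s⁻¹, csat = 56 mM)
    complex with one exchanged + incoming ligand → leaving ligand + complex with two exchanged (k5 = 0.028 M⁻¹ s⁻¹)

The flask kept 27% of its starting complex, less than my 30.6%. The neighbouring flask, charged with 0.90 M of starting complex, takes the same reckoning:

Uptake over supply = 2.31

Exposure = 1.74

Fraction left = 17.6%

That neighbouring flask kept 13% of its starting complex and held 25.6% as complex with two exchanged.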